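The lactone is assembled last: its α-benzyl bond and the aryl–CH2 bond of its β-substituent are cut, which leaves a 5-bromo-2,3-dihydrobenzofuran. The O1–C2(aryl)–C3(CH2OH)–C3a unit of this ring system is the O1–C2–C3 unit of a (2S)-flavanone. One oxidative 1,2-shift of the benzo-ring carbon C4a (ring A) from C4 to C3 contracts the pyranone (ring B), forms the C3–C3a bond, sets C3 trans to the C2 aryl group (ring C) and pushes C4 out of the ring as the ester that becomes CH2OH. The precursor is (2S)-6-bromo-8-methoxyflavanone whose ring C carries 3-methoxy and a 4-pivalate.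

Key step: step 6

Assumption: the face selectivity of the palladium/pyridine-oxazoline aryl addition to chromones is taken to follow that of cyclic enones, so the (R)-ligand should give the 2S flavanone; if the opposite sense is found, the (S)-ligand is used and nothing else changes.

Abbreviations: TBS = tert-butyldimethylsilyl; Piv = pivaloyl.

**Route**

Step 1
Reactants: 1 1-(2-hydroxy-3-methoxyphenyl)ethanone
Product: 2 1-(5-bromo-2-hydroxy-3-methoxyphenyl)ethanone
Conditions: NBS, MeCN, 0 °C → rt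
Reagents that add atoms: N-bromosuccinimide, O=C1CCC(=O)N1Br
Why: Electrophilic aromatic bromination goes para to the free hydroxyl (C5), whose two ortho positions are blocked and which the meta-directing acetyl group reinforces, as in the bromination of o-vanillin.

Step 2
Reactants: 2 1-(5-bromo-2-hydroxy-3-methoxyphenyl)ethanone
Product: 4 6-bromo-8-methoxy-4H-chromen-4-one, via enaminone 3 (not isolated)
Conditions: Me2NCH(OMe)2, toluene, 100 °C; then conc. HCl, CH2Cl2, 40 °C
Reagents that add atoms: N,N-dimethylformamide dimethyl acetal, COC(OC)N(C)C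
Why: Condensation of the acetyl methyl group with the formamide acetal gives the enaminone, and acid-promoted intramolecular addition of the phenol with loss of dimethylamine closes the pyranone (enaminone chromone synthesis).

Step 3
Reactants: 5 4-bromo-2-methoxyphenol
Product: 6 4-bromo-2-methoxyphenyl pivalate
Conditions: PivCl, Et3N, DMAP (cat.), CH2Cl2, 0 °C → rt
Reagents that add atoms: pivaloyl chloride, CC(C)(C)C(Cl)=O
Why: Simple O-acylation of the phenol; the pivalate is chosen because it withdraws electron density from this ring for step 6, resists acidic methanol and is removed by the hydride of step 7.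

Step 4
Reactants: 6 4-bromo-2-methoxyphenyl pivalate
Product: 7 [3-methoxy-4-(pivaloyloxy)phenyl]boronic acid
Conditions: B2(OH)4, Pd(OAc)2 (2 mol%), XPhos (4 mol%), KOAc, EtOH, 80 °C
Reagents that add atoms: tetrahydroxydiboron, OB(O)B(O)O
Why: Miyaura borylation with tetrahydroxydiboron under zerovalent palladium catalysis gives the boronic acid directly, and the hindered aryl pivalate should tolerate KOAc in ethanol.

Step 5
Reactants: 4 6-bromo-8-methoxy-4H-chromen-4-one, 7 [3-methoxy-4-(pivaloyloxy)phenyl]boronic acid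
Product: 8 (2S)-6-bromo-8-methoxy-2-[3-methoxy-4-(pivaloyloxy)phenyl]chroman-4-one
Conditions: Pd(OCOCF3)2 (5 mol%), (R)-4-tert-butyl-2-(pyridin-2-yl)-4,5-dihydrooxazole (6 mol%), NH4PF6 (30 mol%), H2O (5 equiv), ClCH2CH2Cl, 60 °C
Reagents that add atoms: none
Why: Asymmetric conjugate addition of an arylboronic acid to a chromone under divalent palladium/pyridine-oxazoline catalysis (transmetalation, enantio-determining insertion of C2=C3 into the aryl–Pd bond, protonolysis by water); the ligand alone sets C2 as S, and the aryl bromide is inert because no zerovalent palladium is involved.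

Step 6
Reactants: 8 (2S)-6-bromo-8-methoxy-2-[3-methoxy-4-(pivaloyloxy)phenyl]chroman-4-one
Product: 11 methyl (2S,3S)-5-bromo-7-methoxy-2-[3-methoxy-4-(pivaloyloxy)phenyl]-2,3-dihydro-1-benzofuran-3-carboxylate (trans), via enol ether 9 (not isolated), via C3-iodanyl ketal 10 (not isolated)
Conditions: PhI(OAc)2 (1.2 equiv), H2SO4 (conc.), HC(OMe)3, rt
Reagents that add atoms: trimethyl orthoformate, COC(OC)OC
Why: Acid and orthoformate convert the C4 ketone into the 4-methoxy-2H-chromene 9, trivalent iodine adds to C3 on the face opposite the C2 aryl group while methanol adds to C4 to give 10, and the ring A carbon C4a, aligned anti-periplanar to the C3–I bond, migrates from C4 to C3 as iodobenzene departs, leaving C4 as a dimethoxycarbenium ion that ends as the methyl ester. The closest known reaction type is the oxidative ring contraction of flavanones to methyl trans-2-aryl-2,3-dihydrobenzofuran-3-carboxylates with thallium trinitrate or iodine reagents in trimethyl orthoformate, a semipinacol-like 1,2-aryl shift. The five-membered ring is closed not by cyclisation of an open chain but by ring contraction through a bridged phenonium-like transition state in which C4a bonds to C3 with inversion. The new stereocentre C3 is controlled by the resident C2 centre (anti iodination, then invertive migration), and because C3 is α to the ester any cis epimer can be equilibrated to the more stable trans isomer, while C2 is not involved and stays S. The step needs migration of C4a in preference to migration of ring C from C2 (isoflavone) and to elimination (flavone); the ring oxygen ortho to C4a and the electron-poor, pivalate-bearing ring C bias the shift, and the hindered pivalate resists acid methanolysis so that no free phenol meets the oxidant.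

Step 7
Reactants: 11 methyl (2S,3S)-5-bromo-7-methoxy-2-[3-methoxy-4-(pivaloyloxy)phenyl]-2,3-dihydro-1-benzofuran-3-carboxylate
Product: 12 4-[(2S,3R)-5-bromo-3-(hydroxymethyl)-7-methoxy-2,3-dihydro-1-benzofuran-2-yl]-2-methoxyphenol
Conditions: LiAlH4, THF, 0 °C; Rochelle salt work-up
Reagents that add atoms: none
Why: Hydride reduction converts the methyl ester into the primary alcohol and cleaves the aryl pivalate in the same operation, without touching the aryl bromide at 0 °C or either stereocentre (the C3 descriptor changes to R only because the priorities change).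

Step 8
Reactants: 12 4-[(2S,3R)-5-bromo-3-(hydroxymethyl)-7-methoxy-2,3-dihydro-1-benzofuran-2-yl]-2-methoxyphenol
Product: 13 (2S,3R)-5-bromo-3-(TBS-oxymethyl)-2-(4-TBS-oxy-3-methoxyphenyl)-7-methoxy-2,3-dihydro-1-benzofuran
Conditions: TBSCl, imidazole, DMF, rt
Reagents that add atoms: tert-butyldimethylsilyl chloride, CC(C)(C)[Si](C)(C)Cl
Why: Standard silylation of a phenol and a primary alcohol gives ethers that are stable to organometallic reagents and amide bases and fall to fluoride at the end.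

Step 9
Reactants: 14 dibenzyl malonate, 15 (R)-epichlorohydrin
Product: 16 benzyl (1R,5R)-2-oxo-3-oxabicyclo[3.1.0]hexane-1-carboxylate (same spatial arrangement as the well-known ethyl (1S,5R) ester)
Conditions: NaH, THF, 0 → 65 °C
Reagents that add atoms: none
Why: Malonate cyclopropanation–lactonisation with epichlorohydrin: the malonate opens the epoxide at its CH2, the alkoxide displaces chloride to form a new epoxide, the malonate carbanion opens it by 3-exo-tet attack with inversion and the resulting alkoxide lactonises onto the cis ester, so that the R centre of 15 becomes C5 (R) of 16.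

Step 10
Reactants: 13 (2S,3R)-5-bromo-3-(TBS-oxymethyl)-2-(4-TBS-oxy-3-methoxyphenyl)-7-methoxy-2,3-dihydro-1-benzofuran, 16 benzyl (1R,5R)-2-oxo-3-oxabicyclo[3.1.0]hexane-1-carboxylate
Product: 18 benzyl (4R)-4-{[(2S,3R)-3-(TBS-oxymethyl)-2-(4-TBS-oxy-3-methoxyphenyl)-7-methoxy-2,3-dihydro-1-benzofuran-5-yl]methyl}-2-oxotetrahydrofuran-3-carboxylate (C3 epimers), via arylmagnesium bromide 17 (not isolated)
Conditions: Mg, LiCl, THF, rt; then CuI (20 mol%), 16, THF, −30 → 0 °C; aq NH4Cl
Reagents that add atoms: none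
Why: Copper-catalysed homoconjugate addition of an aryl Grignard reagent to a cyclopropane-1,1-dicarbonyl compound, which opens at the unsubstituted cyclopropane CH2 and leaves the stereocentre untouched (C5 of 16 becomes the R β-carbon of the lactone), as used for 4-alkyl and 4-benzyl butyrolactones.

Step 11
Reactants: 18 benzyl (4R)-4-(arylmethyl)-2-oxotetrahydrofuran-3-carboxylate
Product: 20 (4R)-4-{[(2S,3R)-3-(TBS-oxymethyl)-2-(4-TBS-oxy-3-methoxyphenyl)-7-methoxy-2,3-dihydro-1-benzofuran-5-yl]methyl}dihydrofuran-2(3H)-one, via malonic half-acid 19 (not isolated)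
Conditions: H2 (1 atm), Pd/C, EtOAc, rt; filter; toluene, 100 °C
Reagents that add atoms: none
Why: Hydrogenolysis of the benzyl ester (much faster than cleavage of the cyclic benzylic ether in ethyl acetate) and thermal decarboxylation of the malonic half-acid remove the activating group under neutral conditions that spare both silyl ethers, and the α-carbon becomes CH2 so its configuration is irrelevant.

Step 12
Reactants: 21 vanillin
Product: 22 4-(TBS-oxy)-3-methoxybenzaldehyde
Conditions: TBSCl, imidazole, DMF, rt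
Reagents that add atoms: tert-butyldimethylsilyl chloride, CC(C)(C)[Si](C)(C)Cl
Why: Phenol silylation; a silyl ether is needed here because it survives the borohydride of step 16, so that no free para-phenoxide can expel the benzylic ester as a quinone methide.

Step 13
Reactants: 23 methyl vanillate, 24 (4R)-4-benzyl-3-(chloroacetyl)oxazolidin-2-one
Product: 25 methyl 4-{2-[(4R)-4-benzyl-2-oxooxazolidin-3-yl]-2-oxoethoxy}-3-methoxybenzoate
Conditions: K2CO3, NaI (cat.), acetone, 50 °C
Reagents that add atoms: none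
Why: Williamson-type O-alkylation of the phenoxide with an α-halo imide (in situ iodide exchange), an SN2 reaction at a highly activated primary carbon that is faster than attack on the imide carbonyls.

Step 14
Reactants: 25 methyl 4-{2-[(4R)-4-benzyl-2-oxooxazolidin-3-yl]-2-oxoethoxy}-3-methoxybenzoate, 22 4-(TBS-oxy)-3-methoxybenzaldehyde
Product: 27 (4R)-4-benzyl-3-[(2R,3S)-3-hydroxy-3-(4-TBS-oxy-3-methoxyphenyl)-2-(2-methoxy-4-methoxycarbonylphenoxy)propanoyl]oxazolidin-2-one (syn, threo), via Z boron enolate 26 (not isolated)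
Conditions: Bu2BOTf, i-Pr2NEt, CH2Cl2, −78 → 0 °C; 22, −78 → 0 °C; pH 7 buffer, MeOH, H2O2, 0 °C
Reagents that add atoms: none
Why: Evans syn aldol reaction: the Z boron enolate reacts through a closed chair transition state on the face opposite the benzyl group of the R auxiliary, giving the 2R,3S adduct, which fixes the aryloxy-bearing carbon of the target (S in the final compound) and gives the carbinol carbon as the threo epimer.

Step 15
Reactants: 27 syn aldol adduct
Product: 28 (4R)-4-benzyl-3-[(2R,3R)-3-(4-nitrobenzoyloxy)-3-(4-TBS-oxy-3-methoxyphenyl)-2-(2-methoxy-4-methoxycarbonylphenoxy)propanoyl]oxazolidin-2-one (anti, erythro)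
Conditions: 4-O2NC6H4CO2H, PPh3, DIAD, THF, 0 °C → rt
Reagents that add atoms: 4-nitrobenzoic acid, OC(=O)c1ccc(cc1)[N+](=O)[O-]
Why: Mitsunobu esterification with inversion at the benzylic carbinol converts the threo into the erythro series, the rigid imide (allylic strain keeps the α-hydrogen out of alignment) disfavouring elimination.

Step 16
Reactants: 28 anti 4-nitrobenzoate
Product: 29 methyl 4-{[(1R,2S)-1-(4-TBS-oxy-3-methoxyphenyl)-1,3-dihydroxypropan-2-yl]oxy}-3-methoxybenzoate
Conditions: LiBH4, MeOH (2 equiv), THF, 0 °C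
Reagents that add atoms: none
Why: Borohydride reduction cleaves the N-acyl oxazolidinone to the primary alcohol and the electron-poor nitrobenzoate to the secondary alcohol, while the electron-rich methyl benzoate and the aryl silyl ether should react much more slowly at 0 °C.

Step 17
Reactants: 29 erythro diol
Product: 30 methyl 4-{[(1R,2S)-1,3-bis(TBS-oxy)-1-(4-TBS-oxy-3-methoxyphenyl)propan-2-yl]oxy}-3-methoxybenzoate
Conditions: TBSOTf, 2,6-lutidine, CH2Cl2, 0 °C
Reagents that add atoms: tert-butyldimethylsilyl trifluoromethanesulfonate, CC(C)(C)[Si](C)(C)OS(=O)(=O)C(F)(F)F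
Why: The silyl triflate protects the primary and the hindered benzylic hydroxyl in one operation.

Step 18
Reactants: 30 tris-silyl ester
Product: 31 (4-{[(1R,2S)-1,3-bis(TBS-oxy)-1-(4-TBS-oxy-3-methoxyphenyl)propan-2-yl]oxy}-3-methoxyphenyl)methanol
Conditions: i-Bu2AlH, CH2Cl2, −78 °C; Rochelle salt work-up
Reagents that add atoms: none
Why: Aluminium hydride reduction of the aryl ester to the benzylic alcohol, with silyl ethers inert at −78 °C.

Step 19
Reactants: 31 benzylic alcohol
Product: 32 4-(bromomethyl)-1-{[(1R,2S)-1,3-bis(TBS-oxy)-1-(4-TBS-oxy-3-methoxyphenyl)propan-2-yl]oxy}-2-methoxybenzene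
Conditions: CBr4, PPh3, CH2Cl2, 0 °C
Reagents that add atoms: carbon tetrabromide, BrC(Br)(Br)Br
Why: Appel bromination under neutral conditions gives the reactive 4-alkoxybenzyl bromide, which is used at once.

Step 20
Reactants: 20 (4R)-4-(arylmethyl)dihydrofuran-2(3H)-one, 32 benzylic bromide
Product: 34 penta-TBS ether of the target, (3R,4R)-trans lactone, via lithium enolate 33 (not isolated)
Conditions: LiN(SiMe3)2, THF, −78 °C; then 32, −78 → −40 °C
Reagents that add atoms: none
Why: Alkylation of the lactone lithium enolate with a benzylic bromide occurs anti to the β-substituent, giving the trans-3,4-disubstituted lactone (3R) as in classical dibenzylbutyrolactone lignan syntheses.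

Step 21
Reactants: 34 penta-TBS ether of the target
Product: 35 CNP0298853.1, (3R,4R)-3-{4-[(1R,2S)-1,3-dihydroxy-1-(4-hydroxy-3-methoxyphenyl)propan-2-yl]oxy-3-methoxybenzyl}-4-{[(2S,3R)-2-(4-hydroxy-3-methoxyphenyl)-3-(hydroxymethyl)-7-methoxy-2,3-dihydro-1-benzofuran-5-yl]methyl}dihydrofuran-2(3H)-one
Conditions: Bu4NF, AcOH, THF, 0 °C → rt
Reagents that add atoms: none
Why: Fluoride-mediated cleavage of all five silyl ethers, buffered with acetic acid so that the lactone, the phenols and the benzylic ethers are not exposed to strong base.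

**Compound list**

1 | 1-(2-hydroxy-3-methoxyphenyl)ethanone | CC(=O)c1cccc(OC)c1O | starting material
2 | 1-(5-bromo-2-hydroxy-3-methoxyphenyl)ethanone | CC(=O)c1cc(Br)cc(OC)c1O | intermediate
3 | (E)-1-(5-bromo-2-hydroxy-3-methoxyphenyl)-3-(dimethylamino)prop-2-en-1-one | CN(C)/C=C/C(=O)c1cc(Br)cc(OC)c1O | intermediate
4 | 6-bromo-8-methoxy-4H-chromen-4-one | COc1cc(Br)cc2C(=O)C=COc12 | intermediate
5 | 4-bromo-2-methoxyphenol | COc1cc(Br)ccc1O | starting material
6 | 4-bromo-2-methoxyphenyl pivalate | COc1cc(Br)ccc1OC(=O)C(C)(C)C | intermediate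
7 | [3-methoxy-4-(pivaloyloxy)phenyl]boronic acid | COc1cc(B(O)O)ccc1OC(=O)C(C)(C)C | intermediate
8 | (2S)-6-bromo-8-methoxy-2-[3-methoxy-4-(pivaloyloxy)phenyl]chroman-4-one | COc1cc(Br)cc2C(=O)C[C@@H](c3ccc(OC(=O)C(C)(C)C)c(OC)c3)Oc12 | intermediate
9 | (2S)-6-bromo-4,8-dimethoxy-2-[3-methoxy-4-(pivaloyloxy)phenyl]-2H-chromene | COC1=C[C@@H](c2ccc(OC(=O)C(C)(C)C)c(OC)c2)Oc2c(OC)cc(Br)cc12 | intermediate
10 | trans-3-[acetoxy(phenyl)iodanyl]-6-bromo-4,4,8-trimethoxy-2-[3-methoxy-4-(pivaloyloxy)phenyl]chromane (iodine at C3 anti to the C2 aryl group; 2R,3R by the sequence rule, C2 spatially unchanged) | COc1cc(Br)cc2c1O[C@H](c1ccc(OC(=O)C(C)(C)C)c(OC)c1)[C@@H]([I](OC(C)=O)c1ccccc1)C2(OC)OC | intermediate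
11 | methyl (2S,3S)-5-bromo-7-methoxy-2-[3-methoxy-4-(pivaloyloxy)phenyl]-2,3-dihydro-1-benzofuran-3-carboxylate (trans) | Brc1cc(OC)c2c(c1)[C@H](C(=O)OC)[C@@H](c1ccc(OC(=O)C(C)(C)C)c(OC)c1)O2 | intermediate
12 | 4-[(2S,3R)-5-bromo-3-(hydroxymethyl)-7-methoxy-2,3-dihydro-1-benzofuran-2-yl]-2-methoxyphenol | Brc1cc(OC)c2c(c1)[C@H](CO)[C@@H](c1ccc(O)c(OC)c1)O2 | intermediate
13 | (2S,3R)-5-bromo-3-(TBS-oxymethyl)-2-(4-TBS-oxy-3-methoxyphenyl)-7-methoxy-2,3-dihydro-1-benzofuran | Brc1cc(OC)c2c(c1)[C@H](CO[Si](C)(C)C(C)(C)C)[C@@H](c1ccc(O[Si](C)(C)C(C)(C)C)c(OC)c1)O2 | intermediate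
14 | dibenzyl malonate | O=C(CC(=O)OCc1ccccc1)OCc1ccccc1 | starting material
15 | (R)-epichlorohydrin, (2R)-2-(chloromethyl)oxirane | ClC[C@H]1CO1 | starting material
16 | benzyl (1R,5R)-2-oxo-3-oxabicyclo[3.1.0]hexane-1-carboxylate | O=C1OC[C@@H]2C[C@]12C(=O)OCc1ccccc1 | intermediate
17 | arylmagnesium bromide from 13 (MgBr at C5 of the dihydrobenzofuran) | Br[Mg]c1cc(OC)c2c(c1)[C@H](CO[Si](C)(C)C(C)(C)C)[C@@H](c1ccc(O[Si](C)(C)C(C)(C)C)c(OC)c1)O2 | intermediate
18 | benzyl (4R)-4-{[(2S,3R)-3-(TBS-oxymethyl)-2-(4-TBS-oxy-3-methoxyphenyl)-7-methoxy-2,3-dihydro-1-benzofuran-5-yl]methyl}-2-oxotetrahydrofuran-3-carboxylate (C3 epimers) | O=C(OCc1ccccc1)C1C(=O)OC[C@@H]1Cc1cc(OC)c2c(c1)[C@H](CO[Si](C)(C)C(C)(C)C)[C@@H](c1ccc(O[Si](C)(C)C(C)(C)C)c(OC)c1)O2 | intermediate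
19 | (4R)-4-(arylmethyl)-2-oxotetrahydrofuran-3-carboxylic acid corresponding to 18 (C3 epimers) | OC(=O)C1C(=O)OC[C@@H]1Cc1cc(OC)c2c(c1)[C@H](CO[Si](C)(C)C(C)(C)C)[C@@H](c1ccc(O[Si](C)(C)C(C)(C)C)c(OC)c1)O2 | intermediate
20 | (4R)-4-{[(2S,3R)-3-(TBS-oxymethyl)-2-(4-TBS-oxy-3-methoxyphenyl)-7-methoxy-2,3-dihydro-1-benzofuran-5-yl]methyl}dihydrofuran-2(3H)-one | O=C1C[C@@H](Cc2cc(OC)c3c(c2)[C@H](CO[Si](C)(C)C(C)(C)C)[C@@H](c2ccc(O[Si](C)(C)C(C)(C)C)c(OC)c2)O3)CO1 | intermediate
21 | vanillin | COc1cc(C=O)ccc1O | starting material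
22 | 4-(TBS-oxy)-3-methoxybenzaldehyde | COc1cc(C=O)ccc1O[Si](C)(C)C(C)(C)C | intermediate
23 | methyl vanillate (methyl 4-hydroxy-3-methoxybenzoate) | COC(=O)c1ccc(O)c(OC)c1 | starting material
24 | (4R)-4-benzyl-3-(chloroacetyl)oxazolidin-2-one | ClCC(=O)N1C(=O)OC[C@H]1Cc1ccccc1 | starting material
25 | methyl 4-{2-[(4R)-4-benzyl-2-oxooxazolidin-3-yl]-2-oxoethoxy}-3-methoxybenzoate | COC(=O)c1ccc(OCC(=O)N2C(=O)OC[C@H]2Cc2ccccc2)c(OC)c1 | intermediate
26 | Z dibutylboron enolate of 25 | CCCCB(CCCC)O/C(N1C(=O)OC[C@H]1Cc1ccccc1)=C\Oc1ccc(cc1OC)C(=O)OC | intermediate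
27 | (4R)-4-benzyl-3-[(2R,3S)-3-hydroxy-3-(4-TBS-oxy-3-methoxyphenyl)-2-(2-methoxy-4-methoxycarbonylphenoxy)propanoyl]oxazolidin-2-one | COc1cc([C@H](O)[C@H](C(=O)N2C(=O)OC[C@H]2Cc2ccccc2)Oc2ccc(cc2OC)C(=O)OC)ccc1O[Si](C)(C)C(C)(C)C | intermediate
28 | (4R)-4-benzyl-3-[(2R,3R)-3-(4-nitrobenzoyloxy)-3-(4-TBS-oxy-3-methoxyphenyl)-2-(2-methoxy-4-methoxycarbonylphenoxy)propanoyl]oxazolidin-2-one | COc1cc([C@@H](OC(=O)c2ccc(cc2)[N+](=O)[O-])[C@H](C(=O)N2C(=O)OC[C@H]2Cc2ccccc2)Oc2ccc(cc2OC)C(=O)OC)ccc1O[Si](C)(C)C(C)(C)C | intermediate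
29 | methyl 4-{[(1R,2S)-1-(4-TBS-oxy-3-methoxyphenyl)-1,3-dihydroxypropan-2-yl]oxy}-3-methoxybenzoate | COc1cc([C@@H](O)[C@H](CO)Oc2ccc(cc2OC)C(=O)OC)ccc1O[Si](C)(C)C(C)(C)C | intermediate
30 | methyl 4-{[(1R,2S)-1,3-bis(TBS-oxy)-1-(4-TBS-oxy-3-methoxyphenyl)propan-2-yl]oxy}-3-methoxybenzoate | COc1cc([C@@H](O[Si](C)(C)C(C)(C)C)[C@H](CO[Si](C)(C)C(C)(C)C)Oc2ccc(cc2OC)C(=O)OC)ccc1O[Si](C)(C)C(C)(C)C | intermediate
31 | (4-{[(1R,2S)-1,3-bis(TBS-oxy)-1-(4-TBS-oxy-3-methoxyphenyl)propan-2-yl]oxy}-3-methoxyphenyl)methanol | COc1cc([C@@H](O[Si](C)(C)C(C)(C)C)[C@H](CO[Si](C)(C)C(C)(C)C)Oc2ccc(CO)cc2OC)ccc1O[Si](C)(C)C(C)(C)C | intermediate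
32 | 4-(bromomethyl)-1-{[(1R,2S)-1,3-bis(TBS-oxy)-1-(4-TBS-oxy-3-methoxyphenyl)propan-2-yl]oxy}-2-methoxybenzene | COc1cc([C@@H](O[Si](C)(C)C(C)(C)C)[C@H](CO[Si](C)(C)C(C)(C)C)Oc2ccc(CBr)cc2OC)ccc1O[Si](C)(C)C(C)(C)C | intermediate
33 | lithium enolate of lactone 20 | [Li]OC1=C[C@@H](Cc2cc(OC)c3c(c2)[C@H](CO[Si](C)(C)C(C)(C)C)[C@@H](c2ccc(O[Si](C)(C)C(C)(C)C)c(OC)c2)O3)CO1 | intermediate
34 | penta-TBS ether of the target (both phenols, both primary alcohols and the benzylic alcohol silylated; lactone 3R,4R; dihydrobenzofuran 2S,3R; ether unit 1R,2S) | COc1cc([C@@H](O[Si](C)(C)C(C)(C)C)[C@H](CO[Si](C)(C)C(C)(C)C)Oc2ccc(C[C@H]3C(=O)OC[C@@H]3Cc3cc(OC)c4c(c3)[C@H](CO[Si](C)(C)C(C)(C)C)[C@@H](c3ccc(O[Si](C)(C)C(C)(C)C)c(OC)c3)O4)cc2OC)ccc1O[Si](C)(C)C(C)(C)C | intermediate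
35 | CNP0298853.1 | COc1cc([C@@H](O)[C@H](CO)Oc2ccc(C[C@H]3C(=O)OC[C@@H]3Cc3cc(OC)c4c(c3)[C@H](CO)[C@@H](c3ccc(O)c(OC)c3)O4)cc2OC)ccc1O | target

**Step count and risks**

Total step count: 21. Longest linear sequence: 10 steps (1, 2, 5, 6, 7, 8, 10, 11, 20, 21).

Steps most likely to fail:

Step 6. The oxidative shift may be diverted into migration of ring C from C2 to C3, into elimination to the flavone, or into acid-induced opening of the heterocycle with loss of the C2 configuration. The fallback sets out from 8 and keeps the same C4a shift but drives it by a carbene instead of an oxidant. The lithium enolate of 8 (LiN(SiMe3)2, THF, −78 °C) is acylated with CF3CO2CH2CF3 to the 3-trifluoroacetyl flavanone F1. Detrifluoroacetylative diazo transfer (MsN3, Et3N, MeCN) gives the 3-diazo flavanone F2. Photolysis in MeOH (Wolff rearrangement, ring contraction through the ketene) gives the methyl ester as 11 together with its cis epimer F3. DBU in CH2Cl2 equilibrates the mixture at C3 to the trans ester, and the route is rejoined at 11.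

Step 10. The aryl Grignard reagent may be lost by protonation or by direct addition to the lactone or ester carbonyl instead of opening the cyclopropane. The fallback sets out from 13 by way of 17. Transmetalation with ZnCl2 gives the arylzinc chloride F4. Negishi coupling (Pd(PPh3)4, THF) with the known allylic bromide 4-(bromomethyl)furan-2(5H)-one gives the 4-(arylmethyl)furan-2(5H)-one F5. Asymmetric conjugate reduction of the butenolide with copper hydride (Cu(OAc)2, a chiral bisphosphine such as p-Tol-BINAP in the antipode that gives 4R, polymethylhydrosiloxane, t-BuOH) sets the β-stereocentre by catalyst control. The route is rejoined at 20, so steps 9 and 11 are not needed.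

Step 15. The benzylic carbinol may ionise (partial retention) or eliminate to the enol ether instead of undergoing clean inversion. The fallback sets out from 27 and replaces the substitution by an oxidation–reduction at the carbinol carbon. LiBH4 removes the auxiliary to give the threo diol F6. TBSCl (1 equiv) with imidazole silylates the primary hydroxyl selectively to give F7. Dess–Martin periodinane gives the α-aryloxy ketone F8. Chelation-controlled reduction with Zn(BH4)2 in Et2O at −20 °C, with hydride delivered to the chelate of the ketone and the α-aryloxy oxygen, gives the anti (erythro) alcohol F9. TBSOTf with 2,6-lutidine then gives 30, where the route is rejoined.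

Further compounds

F1 | step 6 | (2S)-6-bromo-8-methoxy-2-[3-methoxy-4-(pivaloyloxy)phenyl]-3-(trifluoroacetyl)chroman-4-one (C3 epimers or enol) | COc1cc(Br)cc2C(=O)C(C(=O)C(F)(F)F)[C@@H](c3ccc(OC(=O)C(C)(C)C)c(OC)c3)Oc12
F2 | step 6 | 6-bromo-3-diazo-8-methoxy-2-[3-methoxy-4-(pivaloyloxy)phenyl]chroman-4-one (C2 as in 8) | COc1cc(Br)cc2C(=O)C(=[N+]=[N-])[C@@H](c3ccc(OC(=O)C(C)(C)C)c(OC)c3)Oc12
F3 | step 6 | methyl (2S,3R)-5-bromo-7-methoxy-2-[3-methoxy-4-(pivaloyloxy)phenyl]-2,3-dihydro-1-benzofuran-3-carboxylate (cis) | Brc1cc(OC)c2c(c1)[C@@H](C(=O)OC)[C@@H](c1ccc(OC(=O)C(C)(C)C)c(OC)c1)O2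
F4 | step 10 | arylzinc chloride from 17 (ZnCl at C5 of the dihydrobenzofuran) | Cl[Zn]c1cc(OC)c2c(c1)[C@H](CO[Si](C)(C)C(C)(C)C)[C@@H](c1ccc(O[Si](C)(C)C(C)(C)C)c(OC)c1)O2
F5 | step 10 | 4-{[(2S,3R)-3-(TBS-oxymethyl)-2-(4-TBS-oxy-3-methoxyphenyl)-7-methoxy-2,3-dihydro-1-benzofuran-5-yl]methyl}furan-2(5H)-one | O=C1C=C(Cc2cc(OC)c3c(c2)[C@H](CO[Si](C)(C)C(C)(C)C)[C@@H](c2ccc(O[Si](C)(C)C(C)(C)C)c(OC)c2)O3)CO1
F6 | step 15 | methyl 4-{[(1S,2S)-1-(4-TBS-oxy-3-methoxyphenyl)-1,3-dihydroxypropan-2-yl]oxy}-3-methoxybenzoate (threo) | COc1cc([C@H](O)[C@H](CO)Oc2ccc(cc2OC)C(=O)OC)ccc1O[Si](C)(C)C(C)(C)C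
F7 | step 15 | methyl 4-{[(1S,2S)-3-(TBS-oxy)-1-(4-TBS-oxy-3-methoxyphenyl)-1-hydroxypropan-2-yl]oxy}-3-methoxybenzoate | COc1cc([C@H](O)[C@H](CO[Si](C)(C)C(C)(C)C)Oc2ccc(cc2OC)C(=O)OC)ccc1O[Si](C)(C)C(C)(C)C
F8 | step 15 | methyl 4-{[(2S)-3-(TBS-oxy)-1-(4-TBS-oxy-3-methoxyphenyl)-1-oxopropan-2-yl]oxy}-3-methoxybenzoate | COc1cc(C(=O)[C@H](CO[Si](C)(C)C(C)(C)C)Oc2ccc(cc2OC)C(=O)OC)ccc1O[Si](C)(C)C(C)(C)C
F9 | step 15 | methyl 4-{[(1R,2S)-3-(TBS-oxy)-1-(4-TBS-oxy-3-methoxyphenyl)-1-hydroxypropan-2-yl]oxy}-3-methoxybenzoate (erythro) | COc1cc([C@@H](O)[C@H](CO[Si](C)(C)C(C)(C)C)Oc2ccc(cc2OC)C(=O)OC)ccc1O[Si](C)(C)C(C)(C)C
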